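The earlier runs and the new flask are simulated with constants of no real substance, and the scatter is random.

Reading the oak run for 5.0 h

1. If the reagent were used for product and nothing else, a balance would tell me how hard the flask still works, so I test that balance against the rates. Here are the flasks, readings, conditions, options and questions:

- oak: left-handed substrate 24 mM; right-handed substrate 24 mM; reagent 48 mM; free catalyst 12 µM; the very flask that is asked about, followed so far
- flask: left-handed substrate 24 mM; reagent 48.0 mM; free catalyst 12 µM; right-handed substrate 24 mM; time 5.0 h

- oak (time / h: left-handed product / %, left-handed substrate / %): 0.250: 7.1, 42.9; 0.417: 13.1, 39.9; 0.833: 19.1, 35.4; 1.50: 22.0, 36.8; 3.00: 26.9, 35.2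

(scatter of a reading: 1 percentage point)

- free catalyst is single-handed; left-handed substrate and right-handed substrate are mirror images of each other, charged as a racemate, each of them at the stated concentration
- removed left-handed product is counted in
- additions bring no volume worth counting

- Saturday's: change nothing and wait 10 h more
- Sunday's: at 5.0 h take out 90% of the left-handed product then present, then wait 10 h
- Monday's: at 5.0 h add free catalyst, 100% of the amount charged, then wait 10 h
- Wednesday's: at 5.0 h add reagent, 100% of the amount charged, then wait 10 h

* left-handed product, in percent of the left-handed substrate and right-handed substrate together first charged, at 5.0 h
* which option adds most left-handed product ("none" when 2 percentage points or less is all one gets) (Saturday's / Sunday's / Monday's / Wednesday's / none)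
* left-handed product present, with what was taken out counted in, in percent of the left-handed substrate and right-handed substrate together first charged, after Sunday's
* left-handed product present, with what was taken out counted in, in percent of the left-handed substrate and right-handed substrate together first charged, after Wednesday's

2. I define the drive as the rate of left-handed product per left-handed substrate late in the oak run, divided by the same quantity early on. The early value is 0.662 /h and the late value, between the last two readings, is 0.0928 /h. Neither is a true constant, for reagent and free catalyst are not held, so the ratio belongs to these two stretches, and my reading of the drive for them is 14.0%.

3. The second way is the balance. If one reagent goes per left-handed product, the oak run at 3.00 h keeps 73.1% of its reagent, and the drive ought to stand near that if free catalyst holds.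

4. The two part widely, with 14.0% against 73.1%. The balance is the one that cheats, because it counts product and cannot see a silent loss of reagent or free catalyst. The readings cannot tell me which of the two partners is going, so I can't choose between Monday's and Wednesday's, though Sunday's restores neither.

5. If the drive keeps falling as one over time, the late rate times its mid-time stays constant, and I reckon 30.7% of left-handed product at 5.0 h.

6. The forecast gives 32%, Monday's as best, 41% after Sunday's and 49% after Wednesday's: “Fresh catalyst gives about 53 %, narrowly the best.”

7. The flask gives 29.3% at 5.0 h, and Wednesday's is best with 13 percentage points gained, against 4.5 points for Monday's, 2.6 points for Saturday's and 2.6 points for Sunday's. That puts 31.9% after Sunday's and 41.8% after Wednesday's.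

    reagent + free catalyst + left-handed substrate → free catalyst + left-handed product (k = 40200 /M²/min)
    reagent + free catalyst + right-handed substrate → free catalyst + right-handed product (k = 986 /M²/min)
    left-handed substrate ⇌ right-handed substrate (k = 0.0112 /min)
    2 free catalyst → spent catalyst (k = 309 /M/min)
    reagent ⇌ dormant form (K = 0.340, k = 0.235 /min)
    2 reagent → homo dimer (k = 0.486 /M/min)

8. The shrinking supply of reagent is the main reason this flask stands at 29.3%, since the run with reagent held at its charge reaches 74.3%; at 5.00 h the flask keeps 5.0% of its reagent, where the balance allows 70.7%. Taking the drive as reagent share times free catalyst share, the flask's value at 2.50 h set against its value at 0.500 h is 17.0%, beside my reading 14.0% from two stretches of the oak run. On that same count of shares the flask stands at 1.56% at 5.00 h, Wednesday's lifts it to 32.6%, and Monday's lifts it to 6.59%. The neighbour flask charged with 12 mM of reagent starts at a drive of 25.0% of this flask's and holds 13.0% of left-handed product at 5.0 h.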